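**Plan**

- Retrosynthesis: cut C3–CH2CO2Me (peroxycarbenium ion + silyl ketene acetal). Then cut C5–O1 and C3–O2 of the dioxolane, returning both peroxide oxygens to H2O2 and the C3–C4–C5 unit to a four-membered 2-methyleneoxetane. Then oxetane → β-lactone → 1,3-diol → (E)-allylic alcohol → terminal alkyne → (R)-citronellal + 4-phenylbut-1-ene.
- Forward: the chain is joined first (cross-metathesis, hydrogenation, alkyne, carboalumination), then the tertiary carbinol (Sharpless epoxidation, Red-Al). The oxetane is the first ring (β-lactone, methylenation) and is expanded by H2O2 to the 1,2-dioxolane; the acetate arm comes last.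
- Enabling feature: dioxolane C3 is at the ketone oxidation level (methyl plus an arm that can arrive as an enolate equivalent) and stands 1,3 to the fully substituted C5–O centre across the C4 methylene. The ring O1–O2–C3–C4–C5 therefore maps onto the O–C(=CH2)–CH2–C ring of an enol-ether oxetane whose single ring oxygen is exchanged for O–O.
- Stereochemistry: the side-chain methine (R) is bought with (R)-citronellal. The tertiary C–O centre is set by reagent-controlled Sharpless epoxidation and inverted (R → S at C5) by backside attack of H2O2 in the ring expansion. C3 (R) is set last by substrate control, the nucleophile entering anti to the larger C5 substituent.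

Key step: step 10

Remark: (R)-citronellal of high enantiomeric purity is assumed; C3 of 15 and 16 is a mixture of epimers that converges on the planar ion 18.

**Route**

Step 1
Reactants: 1 (R)-citronellal [(3R)-3,7-dimethyloct-6-enal]; 2 4-phenylbut-1-ene
Product: 3 (3R)-3-methyl-9-phenylnon-6-enal (E/Z mixture)
Conditions: Hoveyda–Grubbs II (3 mol%), 2 (3 equiv), CH2Cl2, 40 °C, N2 sweep
Reagents that add atoms: none
Why: Olefin cross-metathesis exchanges the isopropylidene end of the prenyl-type alkene for the terminal alkene partner, loss of volatile 2-methylpropene driving the equilibrium; the aldehyde and the stereocentre are untouched and E/Z is irrelevant because the alkene is hydrogenated next.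

Step 2
Reactants: 3 (3R)-3-methyl-9-phenylnon-6-enal
Product: 4 (3R)-3-methyl-9-phenylnonanal
Conditions: H2 (1 atm), 10% Pd/C, EtOAc, rt
Reagents that add atoms: none
Why: Heterogeneous catalytic hydrogenation of an isolated disubstituted alkene is much faster than reduction of an aliphatic aldehyde or of the arene under these conditions.

Step 3
Reactants: 4 (3R)-3-methyl-9-phenylnonanal
Product: 5 (4R)-4-methyl-10-phenyldec-1-yne
Conditions: Ohira–Bestmann reagent, K2CO3, MeOH, 0 °C → rt
Reagents that add atoms: dimethyl (1-diazo-2-oxopropyl)phosphonate (CC(=O)C(=[N+]=[N-])P(=O)(OC)OC)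
Why: Seyferth–Gilbert homologation in the Ohira–Bestmann variant converts the aldehyde into the terminal alkyne under mild base; the stereocentre is β to the carbonyl and cannot epimerise.

Step 4
Reactants: 5 (4R)-4-methyl-10-phenyldec-1-yne
Product: 7 (2E,5R)-3,5-dimethyl-11-phenylundec-2-en-1-ol, via alkenylalane 6 (not isolated)
Conditions: AlMe3 (2.5 equiv), Cp2ZrCl2 (0.25 equiv), CH2Cl2, 0 °C → rt; then n-BuLi, THF, −78 °C; (CH2O)n, −78 °C → rt
Reagents that add atoms: trimethylaluminium (C[Al](C)C); formaldehyde as paraformaldehyde (C=O)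
Why: Negishi zirconium-catalysed carboalumination adds Me–Al syn across the terminal alkyne with aluminium at the terminus, and the derived alanate is hydroxymethylated with retention, which fixes the (E)-trisubstituted alkene.

Step 5
Reactants: 7 (2E,5R)-3,5-dimethyl-11-phenylundec-2-en-1-ol
Product: 8 [(2R,3R)-3-methyl-3-[(2R)-2-methyl-8-phenyloctyl]oxiran-2-yl]methanol
Conditions: Ti(Oi-Pr)4 (10 mol%), D-(−)-diethyl tartrate (12 mol%), t-BuOOH (2 equiv, anhydrous), 4 Å MS, CH2Cl2, −20 °C
Reagents that add atoms: tert-butyl hydroperoxide (CC(C)(C)OO)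
Why: Katsuki–Sharpless asymmetric epoxidation; for this geraniol-type (E)-allylic alcohol D-(−)-tartrate delivers oxygen to the face that gives the (2R,3R)-epoxide, so the tertiary C–O centre (future C5) is set by catalyst control.

Step 6
Reactants: 8 [(2R,3R)-3-methyl-3-[(2R)-2-methyl-8-phenyloctyl]oxiran-2-yl]methanol
Product: 9 (3R,5R)-3,5-dimethyl-11-phenylundecane-1,3-diol
Conditions: Red-Al, THF, 0 °C → rt; Rochelle salt work-up
Reagents that add atoms: none
Why: Hydroxyl-directed Red-Al opening of a 2,3-epoxy alcohol delivers hydride intramolecularly to C2 and gives the 1,3-diol, leaving the tertiary C3–O bond and its configuration untouched.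

Step 7
Reactants: 9 (3R,5R)-3,5-dimethyl-11-phenylundecane-1,3-diol
Product: 10 (3R,5R)-3-hydroxy-3,5-dimethyl-11-phenylundecanoic acid
Conditions: TEMPO (cat.), NaClO2, NaOCl (cat.), MeCN/phosphate buffer (pH 6.7), 35 °C
Reagents that add atoms: sodium chlorite ([Na+].[O-]Cl=O)
Why: TEMPO/chlorite oxidation takes the primary alcohol through the aldehyde to the acid near neutral pH, where the tertiary alcohol is inert and retro-aldol cleavage should be slow.

Step 8
Reactants: 10 (3R,5R)-3-hydroxy-3,5-dimethyl-11-phenylundecanoic acid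
Product: 11 (4R)-4-methyl-4-[(2R)-2-methyl-8-phenyloctyl]oxetan-2-one
Conditions: PhSO2Cl, pyridine, 0 °C
Reagents that add atoms: none
Why: Adam β-lactonisation activates the carboxyl group as the mixed sulfonic anhydride and the tertiary hydroxyl attacks the acyl carbon (4-exo-trig), so the carbinol configuration is retained.

Step 9
Reactants: 11 (4R)-4-methyl-4-[(2R)-2-methyl-8-phenyloctyl]oxetan-2-one
Product: 12 (4R)-4-methyl-2-methylidene-4-[(2R)-2-methyl-8-phenyloctyl]oxetane
Conditions: Cp2TiMe2 (2.5 equiv), toluene, 75 °C, dark; filtration through basic alumina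
Reagents that add atoms: dimethyltitanocene ([CH3-].[CH3-].[Ti+4].c1cc[cH-]c1.c1cc[cH-]c1)
Why: Petasis carbonyl methylenation (Cp2Ti=CH2 generated thermally) converts β-lactones into 2-methyleneoxetanes without opening the ring; the quaternary centre is not involved.

Step 10
Reactants: 12 (4R)-4-methyl-2-methylidene-4-[(2R)-2-methyl-8-phenyloctyl]oxetane
Product: 15 (5S)-3,5-dimethyl-5-[(2R)-2-methyl-8-phenyloctyl]-1,2-dioxolan-3-ol, via oxetan-2-ylium ion 13 (not isolated), via hydroperoxy ketone 14 (not isolated)
Conditions: H2O2 (anhydrous, ca. 2 M in Et2O, 15 equiv), TMSOTf (10 mol%), Et2O, −78 → −30 °C; Et3N quench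
Reagents that add atoms: hydrogen peroxide (OO)
Why: Proposed new method: catalytic acid protonates the exocyclic enol ether of 12 at CH2 to give the strained O-alkyl oxocarbenium ion 13, whose tertiary O–C4 bond is cut by backside attack of H2O2 (borderline SN2) to give hydroperoxy ketone 14, which closes at once by 5-exo-trig addition of the OOH terminus to the ketone, so the O–C–CH2–C oxetane becomes the O–O–C–CH2–C dioxolane (ring expansion by one atom, the old ring oxygen ending as the hemiketal OH). The closest known reaction types are the Lewis-acid perhydrolysis of 2,2-disubstituted oxetanes to 3-hydroperoxy alcohols with inversion at the tertiary carbon, the opening of 2-methyleneoxetanes at C4 by protic nucleophiles to give β-substituted methyl ketones, and the spontaneous cyclisation of β-hydroperoxy ketones to 1,2-dioxolan-3-ols. The new stereocentre C5 of the dioxolane (S) arises from the (R) oxetane carbon by inversion and is thus relayed from the Sharpless epoxidation; the hemiketal carbon C3 forms as a mixture, which does not matter because it is planarised in step 12. The step needs attack at the tertiary ring carbon to beat ionisation (racemisation, E1) and capture at the carbenium carbon: in the substrate, ring strain and the neutral ketone leaving group make cleavage of the O–C(tertiary) bond the only irreversible exit, addition of H2O2 to the carbenium carbon being expected to revert, while ether solvent, low temperature and a large excess of anhydrous H2O2 favour the bimolecular path and exclusion of water prevents hydrolysis to the β-hydroxy ketone.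

Step 11
Reactants: 15 (5S)-3,5-dimethyl-5-[(2R)-2-methyl-8-phenyloctyl]-1,2-dioxolan-3-ol
Product: 16 (5S)-3-methoxy-3,5-dimethyl-5-[(2R)-2-methyl-8-phenyloctyl]-1,2-dioxolane
Conditions: MeOH, p-TsOH·H2O (cat.), rt
Reagents that add atoms: methanol (CO)
Why: Acid-catalysed ketalisation of the peroxy hemiketal with methanol is the standard conversion of 1,2-dioxolan-3-ols into 3-alkoxy-1,2-dioxolanes, and the quaternary C5–O bond is not ionised under these conditions.

Step 12
Reactants: 16 (5S)-3-methoxy-3,5-dimethyl-5-[(2R)-2-methyl-8-phenyloctyl]-1,2-dioxolane; 17 tert-butyl[(1-methoxyethenyl)oxy]dimethylsilane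
Product: 19 methyl 2-[(3R,5S)-3,5-dimethyl-5-[(2R)-2-methyl-8-phenyloctyl]-1,2-dioxolan-3-yl]acetate, via peroxycarbenium ion 18 (not isolated)
Conditions: 17 (2.5 equiv), TiCl4 (1.1 equiv), CH2Cl2, −78 °C; NaHCO3 quench
Reagents that add atoms: none
Why: Lewis-acid-mediated substitution of a 3-alkoxy-1,2-dioxolane by a silyl ketene acetal (Mukaiyama-type addition to ion 18) should occur anti to the larger C5 substituent (the branched chain), placing CH2CO2Me cis to the C5 methyl as required for (3R,5S), the minor C3 epimer being removed by chromatography.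

**Compound list**

1 | (3R)-3,7-dimethyloct-6-enal, (R)-citronellal | O=CC[C@H](C)CCC=C(C)C | starting material
2 | 4-phenylbut-1-ene | C=CCCc1ccccc1 | starting material
3 | (3R)-3-methyl-9-phenylnon-6-enal (E/Z mixture, E shown) | O=CC[C@H](C)CC/C=C/CCc1ccccc1 | intermediate
4 | (3R)-3-methyl-9-phenylnonanal | O=CC[C@H](C)CCCCCCc1ccccc1 | intermediate
5 | (4R)-4-methyl-10-phenyldec-1-yne | C#CC[C@H](C)CCCCCCc1ccccc1 | intermediate
6 | [(1E,4R)-2,4-dimethyl-10-phenyldec-1-en-1-yl]dimethylalumane | C[Al](C)/C=C(\C)C[C@H](C)CCCCCCc1ccccc1 | intermediate (not isolated)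
7 | (2E,5R)-3,5-dimethyl-11-phenylundec-2-en-1-ol | OC/C=C(\C)C[C@H](C)CCCCCCc1ccccc1 | intermediate
8 | [(2R,3R)-3-methyl-3-[(2R)-2-methyl-8-phenyloctyl]oxiran-2-yl]methanol | OC[C@H]1O[C@]1(C)C[C@H](C)CCCCCCc1ccccc1 | intermediate
9 | (3R,5R)-3,5-dimethyl-11-phenylundecane-1,3-diol | OCC[C@](C)(O)C[C@H](C)CCCCCCc1ccccc1 | intermediate
10 | (3R,5R)-3-hydroxy-3,5-dimethyl-11-phenylundecanoic acid | OC(=O)C[C@](C)(O)C[C@H](C)CCCCCCc1ccccc1 | intermediate
11 | (4R)-4-methyl-4-[(2R)-2-methyl-8-phenyloctyl]oxetan-2-one | O=C1C[C@@](C)(C[C@H](C)CCCCCCc2ccccc2)O1 | intermediate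
12 | (4R)-4-methyl-2-methylidene-4-[(2R)-2-methyl-8-phenyloctyl]oxetane | C=C1C[C@@](C)(C[C@H](C)CCCCCCc2ccccc2)O1 | intermediate
13 | (4R)-2,4-dimethyl-4-[(2R)-2-methyl-8-phenyloctyl]oxetan-2-ylium (oxocarbenium ion) | CC1=[O+][C@](C)(C[C@H](C)CCCCCCc2ccccc2)C1 | intermediate (not isolated)
14 | (4S,6R)-4-hydroperoxy-4,6-dimethyl-12-phenyldodecan-2-one | CC(=O)C[C@](C)(C[C@H](C)CCCCCCc1ccccc1)OO | intermediate (not isolated)
15 | (5S)-3,5-dimethyl-5-[(2R)-2-methyl-8-phenyloctyl]-1,2-dioxolan-3-ol (both C3 epimers) | CC1(O)C[C@](C)(C[C@H](C)CCCCCCc2ccccc2)OO1 | intermediate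
16 | (5S)-3-methoxy-3,5-dimethyl-5-[(2R)-2-methyl-8-phenyloctyl]-1,2-dioxolane (both C3 epimers) | COC1(C)C[C@](C)(C[C@H](C)CCCCCCc2ccccc2)OO1 | intermediate
17 | tert-butyl[(1-methoxyethenyl)oxy]dimethylsilane | C=C(OC)O[Si](C)(C)C(C)(C)C | starting material
18 | (5S)-3,5-dimethyl-5-[(2R)-2-methyl-8-phenyloctyl]-1,2-dioxolan-3-ylium (peroxycarbenium ion) | CC1=[O+]O[C@@](C)(C[C@H](C)CCCCCCc2ccccc2)C1 | intermediate (not isolated)
19 | methyl 2-[(3R,5S)-3,5-dimethyl-5-[(2R)-2-methyl-8-phenyloctyl]-1,2-dioxolan-3-yl]acetate | COC(=O)C[C@@]1(C)C[C@](C)(C[C@H](C)CCCCCCc2ccccc2)OO1 | target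

**Step count and risks**

Total steps: 12. Longest linear sequence: 12 steps (from 1).

Steps most likely to fail:

1. Step 10 (Proposed new method). What may go wrong: ion 13 may ionise at the tertiary C–O bond before H2O2 arrives, which would erode the configuration of the future C5 and open an E1 elimination path. Alternatively, capture at the carbenium carbon followed by endocyclic opening could divert material to β-hydroxy ketone derivatives.
Fallback (known chemistry, sets out from 12, returns at 16): 12 is hydrolysed (PPTS, wet THF) to (4R,6R)-4-hydroxy-4,6-dimethyl-12-phenyldodecan-2-one F1. NaBH4 gives (4R,6R)-4,6-dimethyl-12-phenyldodecane-2,4-diol F2 (both C2 epimers usable). The secondary hydroxyl is sulfonylated selectively (TsCl, pyridine) to (4R,6R)-4-hydroxy-4,6-dimethyl-12-phenyldodecan-2-yl 4-methylbenzenesulfonate F3, and KOt-Bu closes (2R)-2,4-dimethyl-2-[(2R)-2-methyl-8-phenyloctyl]oxetane F4. The established oxetane perhydrolysis (H2O2, TMSOTf, Et2O, −78 °C) opens F4 at the tertiary carbon with inversion to (4S,6R)-4-hydroperoxy-4,6-dimethyl-12-phenyldodecan-2-ol F5. The OOH group is masked with 2-methoxypropene/PPTS as (4S,6R)-4-[(2-methoxypropan-2-yl)peroxy]-4,6-dimethyl-12-phenyldodecan-2-ol F6, and Dess–Martin oxidation gives (4S,6R)-4-[(2-methoxypropan-2-yl)peroxy]-4,6-dimethyl-12-phenyldodecan-2-one F7. TsOH in MeOH then removes the peroxyketal and closes the ring to 16.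

2. Step 9. What may go wrong: thermal decarboxylative cycloreversion of the β,β-disubstituted β-lactone at the temperature needed to generate Cp2Ti=CH2, and hydrolysis of the enol ether during isolation.
Fallback (sets out from 11, returns at 16): the methyleneoxetane is given up. 11 is opened at the acyl carbon with MeNH(OMe)·HCl/i-PrMgCl to (3R,5R)-3-hydroxy-N-methoxy-N,3,5-trimethyl-11-phenylundecanamide F8, and MeMgBr converts F8 into the β-hydroxy ketone F1 already described. From F1 the reduction, oxetane closure, perhydrolysis, oxidation and ketalisation sequence of the first fallback leads to 16.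

3. Step 12. What may go wrong: insufficient facial discrimination between the methyl and the branched alkyl group at C5 in the capture of ion 18, so that much of the material ends as the C3 epimer.
Fallback (sets out from 16, returns at 19): selectivity is sought by recycling under equilibrating conditions instead of kinetic control. Step 12 is run as described and the epimer methyl 2-[(3S,5S)-3,5-dimethyl-5-[(2R)-2-methyl-8-phenyloctyl]-1,2-dioxolan-3-yl]acetate F9 is collected. A catalytic base (DBU or NaOMe, MeOH) is expected to open it by E1cB loss of the peroxide from the ester enolate to methyl (2E,5S,7R)-5-hydroperoxy-3,5,7-trimethyl-13-phenyltridec-2-enoate F10. Its 5-exo-trig oxa-Michael reclosure redistributes material between F9 and 19, and repeated separation and recycling should convert the unwanted epimer into 19. Neither peroxide carbon bears hydrogen, so Kornblum–DeLaMare cleavage cannot compete, and C5 is not touched.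

**Further compounds**

F1 | step 10 | (4R,6R)-4-hydroxy-4,6-dimethyl-12-phenyldodecan-2-one | CC(=O)C[C@](C)(O)C[C@H](C)CCCCCCc1ccccc1
F2 | step 10 | (4R,6R)-4,6-dimethyl-12-phenyldodecane-2,4-diol (C2 epimers) | CC(O)C[C@](C)(O)C[C@H](C)CCCCCCc1ccccc1
F3 | step 10 | (4R,6R)-4-hydroxy-4,6-dimethyl-12-phenyldodecan-2-yl 4-methylbenzenesulfonate | Cc1ccc(cc1)S(=O)(=O)OC(C)C[C@](C)(O)C[C@H](C)CCCCCCc1ccccc1
F4 | step 10 | (2R)-2,4-dimethyl-2-[(2R)-2-methyl-8-phenyloctyl]oxetane (C4 epimers) | CC1C[C@@](C)(C[C@H](C)CCCCCCc2ccccc2)O1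
F5 | step 10 | (4S,6R)-4-hydroperoxy-4,6-dimethyl-12-phenyldodecan-2-ol | CC(O)C[C@](C)(C[C@H](C)CCCCCCc1ccccc1)OO
F6 | step 10 | (4S,6R)-4-[(2-methoxypropan-2-yl)peroxy]-4,6-dimethyl-12-phenyldodecan-2-ol | CC(O)C[C@](C)(C[C@H](C)CCCCCCc1ccccc1)OOC(C)(C)OC
F7 | step 10 | (4S,6R)-4-[(2-methoxypropan-2-yl)peroxy]-4,6-dimethyl-12-phenyldodecan-2-one | CC(=O)C[C@](C)(C[C@H](C)CCCCCCc1ccccc1)OOC(C)(C)OC
F8 | step 9 | (3R,5R)-3-hydroxy-N-methoxy-N,3,5-trimethyl-11-phenylundecanamide | CON(C)C(=O)C[C@](C)(O)C[C@H](C)CCCCCCc1ccccc1
F9 | step 12 | methyl 2-[(3S,5S)-3,5-dimethyl-5-[(2R)-2-methyl-8-phenyloctyl]-1,2-dioxolan-3-yl]acetate | COC(=O)C[C@]1(C)C[C@](C)(C[C@H](C)CCCCCCc2ccccc2)OO1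
F10 | step 12 | methyl (2E,5S,7R)-5-hydroperoxy-3,5,7-trimethyl-13-phenyltridec-2-enoate | COC(=O)/C=C(\C)C[C@](C)(C[C@H](C)CCCCCCc1ccccc1)OO
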